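**Retrosynthetic overview**

1. Locants follow 12-oxabicyclo[9.1.0]dodecane: C1 and C11 (the CH3-bearing one) are the epoxide carbons, C4 carries CO2H, C4=C5 is the ring alkene, C6 carries the benzoate, C7 is C(CH3)2. The last operations are fluoride cleavage of a 2-(trimethylsilyl)ethyl ester and O-benzoylation of a cyclic allylic alcohol.
2. The 11-membered carbocycle is opened at C5–C6: an open-chain (E)-3-iodoacrylate/neopentyl aldehyde is closed by a ligand-controlled intramolecular Nozaki–Hiyama–Kishi (Ni/Cr) addition, which forms the ring, the C6 stereocentre and the γ-oxy-enoate in one operation.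
3. Enabling feature: C6 is a carbinol flanked by the quaternary C7 (aldehyde without α-hydrogen, gem-dimethyl turn) and by C5, the β-carbon of the acrylic acid C4=C5. The ring neighbours C3 and C6 are cis on that alkene (C6–O trans to CO2H), so the alkenyl–metal bond of an (E)-iodoacrylate points back along the chain and the adduct cannot lactonise.
4. Open chain: (E)-3-iodo-2-alkylacrylic acid from an alkylmalonate and iodoform; alkylmalonate from a homoallylic iodide; E-trisubstituted alkene by Zr-catalysed carboalumination of a terminal alkyne plus ethylene oxide; alkyne from methyl isobutyrate and 5-iodopent-1-yne.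
5. Ring order: oxirane first (Shi epoxidation of the open-chain E-alkene, step 11), carbocycle second (step 13).

Key step: step 13

Remark: the ligand in step 13 is N-[2-(4-isopropyl-4,5-dihydro-1,3-oxazol-2-yl)-6-methylphenyl]methanesulfonamide; it is assumed that the antipode giving Re-face addition to the aldehyde is identified in a pilot coupling with both antipodes.

**Route**

Step 1
Reactants: 1 methyl isobutyrate (methyl 2-methylpropanoate); 2 5-iodopent-1-yne
Product: 3 methyl 2,2-dimethylhept-6-ynoate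
Conditions: LiN(iPr)2, THF, −78 °C; then 2, DMPU, −78 °C to rt
Reagents that add atoms: none
Why: Alkylation of the lithium ester enolate at the primary iodide (SN2, enolate alkylation; at −78 °C faster than proton transfer from the alkyne C–H) assembles the quaternary C7 with both methyl groups and the C8–C10 chain; no stereocentre arises.

Step 2
Reactants: 3 methyl 2,2-dimethylhept-6-ynoate
Product: 4 2,2-dimethylhept-6-yn-1-ol
Conditions: LiAlH4, Et2O, 0 °C; then H2O, aq. NaOH
Reagents that add atoms: none
Why: LiAlH4 reduction of the hindered ester gives the neopentyl alcohol (future C6) while the isolated terminal alkyne stays untouched at 0 °C.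

Step 3
Reactants: 4 2,2-dimethylhept-6-yn-1-ol
Product: 5 1-{[(2,2-dimethylhept-6-yn-1-yl)oxy]methyl}-4-methoxybenzene
Conditions: NaH, 4-methoxybenzyl chloride, Bu4NI (cat.), THF/DMF, 0 °C to rt
Reagents that add atoms: 4-methoxybenzyl chloride, COc1ccc(CCl)cc1
Why: Williamson etherification of the alkoxide (the hydroxyl is far more acidic than the alkyne C–H) installs a PMB ether that withstands the organoaluminium, carbanion and hydroxide steps ahead and can be removed oxidatively.

Step 4
Reactants: 5 1-{[(2,2-dimethylhept-6-yn-1-yl)oxy]methyl}-4-methoxybenzene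
Product: 8 (3E)-9-[(4-methoxyphenyl)methoxy]-4,8,8-trimethylnon-3-en-1-ol, via alkenyl(dimethyl)alane 6 (not isolated), via lithium butylaluminate 7 (not isolated)
Conditions: Me3Al, Cp2ZrCl2 (20 mol %), CH2Cl2, 0 °C to rt; evaporate; n-BuLi, THF/hexane, −78 °C; ethylene oxide, −78 °C to rt; aq. potassium sodium tartrate
Reagents that add atoms: trimethylaluminium, C[Al](C)C; ethylene oxide, C1CO1
Why: Zirconium-catalysed carboalumination (Negishi) adds CH3 and aluminium syn across the alkyne with aluminium at the terminal carbon, which fixes the E geometry of the trisubstituted alkene (future C1–C11), and the derived aluminate opens ethylene oxide with retention at the alkenyl carbon to add C2 and C3.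

Step 5
Reactants: 8 (3E)-9-[(4-methoxyphenyl)methoxy]-4,8,8-trimethylnon-3-en-1-ol
Product: 9 1-({[(6E)-9-iodo-2,2,6-trimethylnon-6-en-1-yl]oxy}methyl)-4-methoxybenzene
Conditions: I2, PPh3, imidazole, CH2Cl2, 0 °C
Reagents that add atoms: iodine, [I][I]
Why: Appel-type iodination converts the unhindered primary alcohol into the iodide by SN2 displacement of an alkoxyphosphonium ion, leaving alkene and PMB ether intact.

Step 6
Reactants: 9 1-({[(6E)-9-iodo-2,2,6-trimethylnon-6-en-1-yl]oxy}methyl)-4-methoxybenzene; 10 diethyl malonate (excess)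
Product: 11 diethyl 2-[(3E)-9-[(4-methoxyphenyl)methoxy]-4,8,8-trimethylnon-3-en-1-yl]propanedioate
Conditions: NaH, THF/DMF, 0 °C; then 9, 60 °C
Reagents that add atoms: none
Why: Malonic ester alkylation (SN2) with the soft, weakly basic sodium malonate, used in excess to suppress dialkylation and elimination to the diene, brings in C4 and the future carboxyl carbon.

Step 7
Reactants: 11 diethyl 2-[(3E)-9-[(4-methoxyphenyl)methoxy]-4,8,8-trimethylnon-3-en-1-yl]propanedioate
Product: 12 diethyl 2-(diiodomethyl)-2-[(3E)-9-[(4-methoxyphenyl)methoxy]-4,8,8-trimethylnon-3-en-1-yl]propanedioate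
Conditions: NaH, Et2O, reflux; then CHI3, reflux
Reagents that add atoms: iodoform, IC(I)I
Why: The sodium enolate of the alkylmalonate captures diiodocarbene generated from iodoform (known for simple 2-alkylmalonates), which attaches C5 as a CHI2 group to the fully substituted malonate carbon.

Step 8
Reactants: 12 diethyl 2-(diiodomethyl)-2-[(3E)-9-[(4-methoxyphenyl)methoxy]-4,8,8-trimethylnon-3-en-1-yl]propanedioate
Product: 13 (2E)-3-iodo-2-[(3E)-9-[(4-methoxyphenyl)methoxy]-4,8,8-trimethylnon-3-en-1-yl]prop-2-enoic acid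
Conditions: KOH, EtOH/H2O, reflux; then 1 M HCl, 0 °C
Reagents that add atoms: potassium hydroxide, [K+].[OH-]
Why: Saponification followed by decarboxylative anti-elimination of iodide from the malonate dianion is the established route to (E)-3-iodo-2-alkylacrylic acids, so the iodine should end up cis to the C3 chain and trans to CO2H as needed for the ring-cis alkene.

Step 9
Reactants: 13 (2E)-3-iodo-2-[(3E)-9-[(4-methoxyphenyl)methoxy]-4,8,8-trimethylnon-3-en-1-yl]prop-2-enoic acid
Product: 14 2-(trimethylsilyl)ethyl (2E)-3-iodo-2-[(3E)-9-[(4-methoxyphenyl)methoxy]-4,8,8-trimethylnon-3-en-1-yl]prop-2-enoate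
Conditions: 2-(trimethylsilyl)ethanol, DCC, DMAP (cat.), CH2Cl2, 0 °C to rt
Reagents that add atoms: 2-(trimethylsilyl)ethanol, C[Si](C)(C)CCO
Why: Steglich esterification gives an ester that is inert to the coming oxidations and organochromium chemistry and is cleaved by fluoride without touching a benzoate.

Step 10
Reactants: 14 2-(trimethylsilyl)ethyl (2E)-3-iodo-2-[(3E)-9-[(4-methoxyphenyl)methoxy]-4,8,8-trimethylnon-3-en-1-yl]prop-2-enoate
Product: 15 2-(trimethylsilyl)ethyl (2E)-2-[(3E)-9-hydroxy-4,8,8-trimethylnon-3-en-1-yl]-3-iodoprop-2-enoate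
Conditions: DDQ, CH2Cl2/pH 7 buffer, 0 °C
Reagents that add atoms: none
Why: DDQ removes the PMB ether by oxidative (hydride-abstraction) cleavage of the electron-rich benzylic ether, to which the isolated alkene, the iodoacrylate and the silyl ester are inert.

Step 11
Reactants: 15 2-(trimethylsilyl)ethyl (2E)-2-[(3E)-9-hydroxy-4,8,8-trimethylnon-3-en-1-yl]-3-iodoprop-2-enoate
Product: 16 2-(trimethylsilyl)ethyl (2E)-2-{2-[(2R,3R)-3-(5-hydroxy-4,4-dimethylpentyl)-3-methyloxiran-2-yl]ethyl}-3-iodoprop-2-enoate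
Conditions: D-fructose-derived ketone of the Shi epoxidation (1,2:4,5-di-O-isopropylidene-β-D-erythro-hexo-2,3-diulo-2,6-pyranose, 30 mol %), Oxone (2KHSO5·KHSO4·K2SO4), K2CO3, Bu4NHSO4 (cat.), Na2B4O7 buffer, MeCN/CH2(OMe)2/H2O, 0 °C
Reagents that add atoms: potassium peroxymonosulfate (the oxidant in Oxone; oxygen delivered through the dioxirane of the ketone), [K+].OOS(=O)(=O)[O-]
Why: Shi epoxidation: the chiral dioxirane attacks only the electron-rich E-trisubstituted alkene (the iodoacrylate is electron-poor) through the spiro transition state, which for the D-fructose-derived ketone is expected to deliver the (R,R)-epoxide, that is C1 and C11 of the target.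

Step 12
Reactants: 16 2-(trimethylsilyl)ethyl (2E)-2-{2-[(2R,3R)-3-(5-hydroxy-4,4-dimethylpentyl)-3-methyloxiran-2-yl]ethyl}-3-iodoprop-2-enoate
Product: 17 2-(trimethylsilyl)ethyl (2E)-2-{2-[(2R,3R)-3-(4,4-dimethyl-5-oxopentyl)-3-methyloxiran-2-yl]ethyl}-3-iodoprop-2-enoate
Conditions: Pr4N[RuO4] (5 mol %), 4-methylmorpholine N-oxide, 4 Å molecular sieves, CH2Cl2, rt
Reagents that add atoms: none
Why: Ley–Griffith oxidation under neutral, anhydrous conditions stops at the non-enolisable neopentyl aldehyde and spares epoxide, vinyl iodide and ester.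

Step 13
Reactants: 17 2-(trimethylsilyl)ethyl (2E)-2-{2-[(2R,3R)-3-(4,4-dimethyl-5-oxopentyl)-3-methyloxiran-2-yl]ethyl}-3-iodoprop-2-enoate
Product: 20 2-(trimethylsilyl)ethyl (1R,4E,6R,11R)-6-hydroxy-7,7,11-trimethyl-12-oxabicyclo[9.1.0]dodec-4-ene-4-carboxylate, via alkenylchromium dichloride 18 (not isolated), via chromium alkoxide 19 (not isolated)
Conditions: CrCl2 (8 equiv), chiral oxazoline–sulfonamide ligand (8.8 equiv), Et3N (8.8 equiv), NiCl2 (0.2 equiv), THF, rt; 17 added by syringe pump over 12 h (final 2 mM); then aq. sodium serinate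
Reagents that add atoms: none
Why: Zerovalent nickel, formed from NiCl2 by CrCl2, inserts into the C5–I bond with retention, and transmetalation to trivalent chromium gives the alkenylchromium 18, which adds to the C6 aldehyde inside the ligand sphere to give alkoxide 19 and, on work-up, 20 (Nozaki–Hiyama–Kishi reaction). The closest known reaction type is the asymmetric Ni/Cr-mediated alkenyl iodide–aldehyde coupling with stoichiometric chiral oxazoline–sulfonamide ligands, together with its use for medium-ring and macrocyclic closures and for couplings of (E)-3-iodo-2-alkylacrylates. The 11-membered carbocycle closes by an 11-exo-trig addition to the carbonyl group, the C4=C5 double bond ending up endocyclic with C3 and C6 cis. The new stereocentre C6 is set by the ligand on chromium, which is chosen to shield the Si face of the aldehyde so that C5 adds to the Re face (6R); the epoxide stereocentres are too remote to compete. Ring closure must beat oligomerisation and the alkene geometry must survive: pseudo-high dilution, the gem-dimethyl group at C7 (non-enolisable aldehyde, Thorpe–Ingold effect) and the (E)-iodoacrylate geometry, which points the C5–Cr bond back along the chain, serve the first, and retention in the Ni/Cr manifold serves the second. Because C6–O is trans to the ester across C4=C5 the alkoxide cannot lactonise, and the amine-buffered medium without added Lewis acid should leave the epoxide intact.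

Step 14
Reactants: 20 2-(trimethylsilyl)ethyl (1R,4E,6R,11R)-6-hydroxy-7,7,11-trimethyl-12-oxabicyclo[9.1.0]dodec-4-ene-4-carboxylate
Product: 21 2-(trimethylsilyl)ethyl (1R,4E,6R,11R)-6-(benzoyloxy)-7,7,11-trimethyl-12-oxabicyclo[9.1.0]dodec-4-ene-4-carboxylate
Conditions: benzoic anhydride, DMAP, Et3N, CH2Cl2, rt to 40 °C
Reagents that add atoms: benzoic anhydride, O=C(OC(=O)c1ccccc1)c1ccccc1
Why: DMAP-catalysed acyl transfer (Steglich-type acylation) from benzoic anhydride esterifies the hindered allylic alcohol with retention at C6, and the chloride-free medium protects the epoxide.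

Step 15
Reactants: 21 2-(trimethylsilyl)ethyl (1R,4E,6R,11R)-6-(benzoyloxy)-7,7,11-trimethyl-12-oxabicyclo[9.1.0]dodec-4-ene-4-carboxylate
Product: 22 (1R,4E,6R,11R)-6-(benzoyloxy)-7,7,11-trimethyl-12-oxabicyclo[9.1.0]dodec-4-ene-4-carboxylic acid
Conditions: Bu4NF, THF, 0 °C; then aq. NH4Cl
Reagents that add atoms: none
Why: Fluoride attacks silicon and triggers β-elimination of ethene and the carboxylate (2-(trimethylsilyl)ethyl ester cleavage), conditions under which the hindered benzoate, the epoxide and the E-alkene should persist.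

**Compound list**

1 | methyl isobutyrate (methyl 2-methylpropanoate) | COC(=O)C(C)C | starting material
2 | 5-iodopent-1-yne | ICCCC#C | starting material
3 | methyl 2,2-dimethylhept-6-ynoate | COC(=O)C(C)(C)CCCC#C | intermediate
4 | 2,2-dimethylhept-6-yn-1-ol | OCC(C)(C)CCCC#C | intermediate
5 | 1-{[(2,2-dimethylhept-6-yn-1-yl)oxy]methyl}-4-methoxybenzene | COc1ccc(COCC(C)(C)CCCC#C)cc1 | intermediate
6 | [(1E)-7-[(4-methoxyphenyl)methoxy]-2,6,6-trimethylhept-1-en-1-yl]dimethylalane | C[Al](C)/C=C(\C)CCCC(C)(C)COCc1ccc(OC)cc1 | intermediate (not isolated)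
7 | lithium butyl[(1E)-7-[(4-methoxyphenyl)methoxy]-2,6,6-trimethylhept-1-en-1-yl]dimethylaluminate | [Li+].CCCC[Al-](C)(C)/C=C(\C)CCCC(C)(C)COCc1ccc(OC)cc1 | intermediate (not isolated)
8 | (3E)-9-[(4-methoxyphenyl)methoxy]-4,8,8-trimethylnon-3-en-1-ol | OCC/C=C(\C)CCCC(C)(C)COCc1ccc(OC)cc1 | intermediate
9 | 1-({[(6E)-9-iodo-2,2,6-trimethylnon-6-en-1-yl]oxy}methyl)-4-methoxybenzene | ICC/C=C(\C)CCCC(C)(C)COCc1ccc(OC)cc1 | intermediate
10 | diethyl malonate | CCOC(=O)CC(=O)OCC | starting material
11 | diethyl 2-[(3E)-9-[(4-methoxyphenyl)methoxy]-4,8,8-trimethylnon-3-en-1-yl]propanedioate | CCOC(=O)C(CC/C=C(\C)CCCC(C)(C)COCc1ccc(OC)cc1)C(=O)OCC | intermediate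
12 | diethyl 2-(diiodomethyl)-2-[(3E)-9-[(4-methoxyphenyl)methoxy]-4,8,8-trimethylnon-3-en-1-yl]propanedioate | CCOC(=O)C(CC/C=C(\C)CCCC(C)(C)COCc1ccc(OC)cc1)(C(I)I)C(=O)OCC | intermediate
13 | (2E)-3-iodo-2-[(3E)-9-[(4-methoxyphenyl)methoxy]-4,8,8-trimethylnon-3-en-1-yl]prop-2-enoic acid | OC(=O)/C(CC/C=C(\C)CCCC(C)(C)COCc1ccc(OC)cc1)=C/I | intermediate
14 | 2-(trimethylsilyl)ethyl (2E)-3-iodo-2-[(3E)-9-[(4-methoxyphenyl)methoxy]-4,8,8-trimethylnon-3-en-1-yl]prop-2-enoate | C[Si](C)(C)CCOC(=O)/C(CC/C=C(\C)CCCC(C)(C)COCc1ccc(OC)cc1)=C/I | intermediate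
15 | 2-(trimethylsilyl)ethyl (2E)-2-[(3E)-9-hydroxy-4,8,8-trimethylnon-3-en-1-yl]-3-iodoprop-2-enoate | C[Si](C)(C)CCOC(=O)/C(CC/C=C(\C)CCCC(C)(C)CO)=C/I | intermediate
16 | 2-(trimethylsilyl)ethyl (2E)-2-{2-[(2R,3R)-3-(5-hydroxy-4,4-dimethylpentyl)-3-methyloxiran-2-yl]ethyl}-3-iodoprop-2-enoate | OCC(C)(C)CCC[C@@]1(C)O[C@@H]1CC/C(=C\I)C(=O)OCC[Si](C)(C)C | intermediate
17 | 2-(trimethylsilyl)ethyl (2E)-2-{2-[(2R,3R)-3-(4,4-dimethyl-5-oxopentyl)-3-methyloxiran-2-yl]ethyl}-3-iodoprop-2-enoate | O=CC(C)(C)CCC[C@@]1(C)O[C@@H]1CC/C(=C\I)C(=O)OCC[Si](C)(C)C | intermediate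
18 | alkenylchromium dichloride derived from 17 (sulfonamide ligand and THF on chromium omitted) | O=CC(C)(C)CCC[C@@]1(C)O[C@@H]1CC/C(=C\[Cr](Cl)Cl)C(=O)OCC[Si](C)(C)C | intermediate (not isolated)
19 | chromium alkoxide of 20 (ligand on chromium omitted) | CC1(C)CCC[C@@]2(C)O[C@@H]2CC/C(C(=O)OCC[Si](C)(C)C)=C\[C@H]1O[Cr](Cl)Cl | intermediate (not isolated)
20 | 2-(trimethylsilyl)ethyl (1R,4E,6R,11R)-6-hydroxy-7,7,11-trimethyl-12-oxabicyclo[9.1.0]dodec-4-ene-4-carboxylate | CC1(C)CCC[C@@]2(C)O[C@@H]2CC/C(C(=O)OCC[Si](C)(C)C)=C\[C@H]1O | intermediate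
21 | 2-(trimethylsilyl)ethyl (1R,4E,6R,11R)-6-(benzoyloxy)-7,7,11-trimethyl-12-oxabicyclo[9.1.0]dodec-4-ene-4-carboxylate | CC1(C)CCC[C@@]2(C)O[C@@H]2CC/C(C(=O)OCC[Si](C)(C)C)=C\[C@H]1OC(=O)c1ccccc1 | intermediate
22 | (1R,4E,6R,11R)-6-(benzoyloxy)-7,7,11-trimethyl-12-oxabicyclo[9.1.0]dodec-4-ene-4-carboxylic acid | CC1(C)CCC[C@@]2(C)O[C@@H]2CC/C(C(=O)O)=C\[C@H]1OC(=O)c1ccccc1 | target

**Step count**

Total: 15 steps. Longest linear sequence: 15 steps (1 to 22; the route is linear).

**Steps most likely to fail**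

Step 13. The ligand on chromium may not override the facial preference that the closing 11-membered ring imposes on the aldehyde, so that C6 is formed with poor selectivity (and, if dilution is inadequate, bimolecular coupling competes with closure). The fallback sets C6 by reduction instead of by the C–C bond formation. It sets out from 17, which would be cyclised without chiral ligand (CrCl2, NiCl2 cat., DMSO/THF, high dilution) to a mixture of 20 and its C6 epimer, 2-(trimethylsilyl)ethyl (1R,4E,6S,11R)-6-hydroxy-7,7,11-trimethyl-12-oxabicyclo[9.1.0]dodec-4-ene-4-carboxylate F1. The mixture would be oxidised (Pr4N[RuO4], 4-methylmorpholine N-oxide) to the macrocyclic enone, 2-(trimethylsilyl)ethyl (1R,4E,11R)-7,7,11-trimethyl-6-oxo-12-oxabicyclo[9.1.0]dodec-4-ene-4-carboxylate F2. F2 would then be reduced 1,2 under reagent control (CBS oxazaborolidine, catecholborane, −78 °C, catalyst antipode assigned for the 6R alcohol), which comes back to the route at 20.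

Step 11. The dioxirane may oxidise at the iodine of the iodoacrylate in competition with the alkene, or the enantiofacial control on the open chain may be insufficient. The fallback postpones the epoxidation until the iodide is gone. It sets out from 15, which would be oxidised (Pr4N[RuO4], 4-methylmorpholine N-oxide) to 2-(trimethylsilyl)ethyl (2E)-3-iodo-2-[(3E)-4,8,8-trimethyl-9-oxonon-3-en-1-yl]prop-2-enoate F3. F3 would be closed under the conditions of step 13 to 2-(trimethylsilyl)ethyl (1E,3R,8E)-3-hydroxy-4,4,8-trimethylcycloundeca-1,8-diene-1-carboxylate F4 and benzoylated as in step 14 to 2-(trimethylsilyl)ethyl (1E,3R,8E)-3-(benzoyloxy)-4,4,8-trimethylcycloundeca-1,8-diene-1-carboxylate F5. The only electron-rich alkene of F5 would then be epoxidised with the same Shi ketone, the reagent acting on the exposed outer face of the ring E-alkene, which comes back to the route at 21.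

Step 15. Basic fluoride may cleave or shift the C6 benzoate or deconjugate the γ-acyloxy enoate by γ-deprotonation. The fallback inverts the order of ester cleavage and acylation so that the benzoate never meets fluoride. It sets out from 20, which would be treated with Bu4NF to give (1R,4E,6R,11R)-6-hydroxy-7,7,11-trimethyl-12-oxabicyclo[9.1.0]dodec-4-ene-4-carboxylic acid F6. F6 would be treated with excess benzoic anhydride, DMAP and Et3N to give benzoic (1R,4E,6R,11R)-6-(benzoyloxy)-7,7,11-trimethyl-12-oxabicyclo[9.1.0]dodec-4-ene-4-carboxylic anhydride F7. The anhydride function of F7 would be hydrolysed during work-up with aqueous NaHCO3/pyridine (either mode of cleavage gives the acid), which comes back to the route at 22.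

**Further compounds**

F1 | step 13 | 2-(trimethylsilyl)ethyl (1R,4E,6S,11R)-6-hydroxy-7,7,11-trimethyl-12-oxabicyclo[9.1.0]dodec-4-ene-4-carboxylate | CC1(C)CCC[C@@]2(C)O[C@@H]2CC/C(C(=O)OCC[Si](C)(C)C)=C\[C@@H]1O
F2 | step 13 | 2-(trimethylsilyl)ethyl (1R,4E,11R)-7,7,11-trimethyl-6-oxo-12-oxabicyclo[9.1.0]dodec-4-ene-4-carboxylate | CC1(C)CCC[C@@]2(C)O[C@@H]2CC/C(C(=O)OCC[Si](C)(C)C)=C\C1=O
F3 | step 11 | 2-(trimethylsilyl)ethyl (2E)-3-iodo-2-[(3E)-4,8,8-trimethyl-9-oxonon-3-en-1-yl]prop-2-enoate | C[Si](C)(C)CCOC(=O)/C(CC/C=C(\C)CCCC(C)(C)C=O)=C/I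
F4 | step 11 | 2-(trimethylsilyl)ethyl (1E,3R,8E)-3-hydroxy-4,4,8-trimethylcycloundeca-1,8-diene-1-carboxylate | CC1(C)CCC/C(C)=C/CC/C(C(=O)OCC[Si](C)(C)C)=C\[C@H]1O
F5 | step 11 | 2-(trimethylsilyl)ethyl (1E,3R,8E)-3-(benzoyloxy)-4,4,8-trimethylcycloundeca-1,8-diene-1-carboxylate | CC1(C)CCC/C(C)=C/CC/C(C(=O)OCC[Si](C)(C)C)=C\[C@H]1OC(=O)c1ccccc1
F6 | step 15 | (1R,4E,6R,11R)-6-hydroxy-7,7,11-trimethyl-12-oxabicyclo[9.1.0]dodec-4-ene-4-carboxylic acid | CC1(C)CCC[C@@]2(C)O[C@@H]2CC/C(C(=O)O)=C\[C@H]1O
F7 | step 15 | benzoic (1R,4E,6R,11R)-6-(benzoyloxy)-7,7,11-trimethyl-12-oxabicyclo[9.1.0]dodec-4-ene-4-carboxylic anhydride | CC1(C)CCC[C@@]2(C)O[C@@H]2CC/C(C(=O)OC(=O)c2ccccc2)=C\[C@H]1OC(=O)c1ccccc1
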